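## The problem

Vitekwangin B (22) is a 1-aryl-1,2-dihydronaphthalene. Ring A (C4a–C8a, hydroxyl on C7, methoxyl on C8) is fused to ring B, which carries ring C (3,4-dimethoxyphenyl) on C1, a hydroxymethyl group on C2 and a formyl group on C3 of the C3=C4 double bond; this numbering is used throughout. The only stereocentres are C1 (S) and C2 (R), adjacent and trans. Nothing else in the molecule can direct them, so the step that joins C1 to C2 has to set both. The finished chromophore is fragile: a para-hydroxycinnamaldehyde inside a dihydronaphthalene that can lose two hydrogens to become a naphthalene, with a doubly benzylic C1–H and a free phenol, so enal and phenol should appear last. Ring B has to be closed at C4a although ring C offers an ortho carbon that is just as well placed and just as electron-rich, which makes any acid-mediated closure ambiguous. The two oxygens of ring A must also be told apart. The feature that answers these points is the C8 oxygen: it is ortho to C8a, the carbon that bears C1, so a free C8 phenol makes C1 the exocyclic carbon of an ortho-quinone methide and can then hold the C2 carboxyl carbon (the later CH2OH) as a six-membered aryl lactone. The C7 oxygen is para to C4a and, as a phenoxide, can steer the closure of ring B to that carbon alone.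

## Retrosynthesis

**C3–CHO and the two O–Si bonds.** Target 22 is traced to its bis-silyl ether 21, and removal of the formyl carbon leads to the dihydronaphthalene 20. An enal carried from earlier would not pass the hydrogenolysis and the basic ring closure used before this point. An aldol condensation onto a ring A aldehyde is excluded because a formyl group cannot be placed selectively on C4a. Compound 20 lacks the most sensitive function of the target. The forward step must formylate the styrene-type C3=C4 bond beside two alkoxyarene rings; the para silyloxy group on C7 polarises the alkene toward C3.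

**C4–C4a together with the C3=C4 unsaturation.** Desilylation of the phenol gives 19, and cutting C4–C4a (with water added back across C3=C4) opens ring B to the phenolic aldehyde 17. A Friedel–Crafts closure under acid would let ring C compete. Under base only the C7 phenoxide is nucleophilic, and the tether reaches only its para carbon C4a. Compound 17 is acyclic, with both stereocentres on one rotatable bond. The forward reaction must favour intramolecular hydroxyalkylation over intermolecular aldol chemistry and must stop at the dihydronaphthalene.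

**Functional-group changes back to the diol.** Aldehyde 17 comes from its benzyl ether 16, this from the terminal alkene 15, this from the primary alcohol 14, and this from the phenol 13. No skeletal bond is cut; the order is set by compatibility. The alkene must be cleaved before hydrogenolysis. The C8 oxygen is methylated while it is the only phenol. The primary alcohol is capped so that it can form neither a lactol nor an ether bridge to C4. Each forward step is a routine chemoselective operation.

**The aryl ester C–O bond.** Diol 13 is the reduction product of the dihydrocoumarin 12, in which O8 is tied to the C2 carboxyl carbon. The lactone fixes C1 and C2 in a ring where they are cis. Because that ring contains the carboxyl carbon and not C3, cis in the lactone becomes trans in ring B. The forward reduction must be faster than epimerisation at the lactone α-carbon.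

**C1–C2 and the lactone C–O bond (key disconnection).** Lactone 12 is divided into the ortho-quinone methide 10 and the azolium enolate 11, which come from the sulfone 7 and 2-chloropent-4-enal 9. This cut makes the bond between the two stereocentres under catalyst control and uses only a function the target already owns, the C8 oxygen. A conjugate arylation at C1 or a cycloaddition across ring B would need an auxiliary or an extra handle. A tricyclic compound with two stereocentres falls back to two racemic fragments whose stereocentres are erased in the flask. The forward reaction has to be an enantio- and cis-selective formal (4+2) annulation.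

**The fragments.** Sulfone 7 arises by C–S bond formation from benzhydrol 5 and the sulfinate 6. Compound 5 comes from addition of the Grignard reagent 4 (from 4-bromoveratrole 3) to aldehyde 2, which forms the C1–ring C bond. Aldehyde 2 is the selective mono-benzyl ether of 2,3-dihydroxybenzaldehyde 1; its benzyl group marks the later O7. Chloroaldehyde 9 is made from pent-4-enal 8. All that is asked of these steps is regioselective O-alkylation of 1 and clean ionisation of 5.

## Roads not taken

**Alternative 1:** an aryne Diels–Alder reaction that cuts C4a–C4 and C8a–C1 at once. CsF would release the aryne from the ortho-silylaryl triflate A1, and the 2-aminodiene A2, carrying a methoxymethylpyrrolidine auxiliary (enantiomer chosen for the S configuration at C1), would add to give the cyclic enamine A3.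
- Merits: ring B is made in one step from two simple pieces. The inductive effect of the C8 methoxyl directs the nucleophilic diene terminus to the distal aryne carbon, which is the required orientation. The enamine leaves a carbonyl equivalent on C3.
- Weak points: only C1 is set, by an auxiliary on nitrogen remote from the reacting terminus and in the early transition state of an aryne, so facial selectivity is doubtful. The kinetic C2=C3 enamine of A3 must be hydroxymethylated at C2 before it moves into conjugation with ring A, since the benzylic C4 is the preferred enolisation site. C2 then has to be set trans by the substrate, and the C3 carbonyl still has to become the enal.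
- Comparison: this road reaches the carbon skeleton in fewer steps and would be shorter overall if the stereochemistry held. The chosen plan sets against it a catalytic step that fixes both centres with the C2 carbon substituent already in place, at the price of a longer endgame.

**Alternative 2:** an intramolecular Diels–Alder reaction of a masked ortho-quinone ketal that cuts C1–C8a and C2–C3. The dienone ketal A4 would cyclise through its C8a=C4a–C4=C3 diene onto the tethered cinnamyl alkene, lose methanol and tautomerise to the phenolic lactone A5.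
- Merits: it is by far the shortest route. The trans C1/C2 relation follows from the E-alkene. The 7-hydroxy-8-methoxy pattern is produced by the rearomatisation itself. A5 holds every carbon of the target and needs only reduction and allylic oxidation.
- Weak points: A4 has no stereocentre and no reliable catalytic enantioselective version of this cycloaddition exists, so the product would be racemic. Such dienones usually react through their ring diene or dimerise. The ester tether must adopt its unfavourable s-cis form, which calls for heat that the dienone tolerates poorly.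
- Comparison: for racemic material this road is clearly better in step count. For the single enantiomer the chosen plan is preferred because its absolute configuration comes from a catalyst; it has to accept roughly three times as many steps.

**Alternative 3:** auxiliary-controlled conjugate arylation that cuts the C1–ring C bond and the C2–CH2OH bond. The Grignard reagent 4 with CuBr·SMe2 would add to the N-cinnamoyl 4-phenyloxazolidinone A6, and hydroxymethylation of the enolate would give A7.
- Merits: both stereocentres come from one operation with a well-understood auxiliary. The bromine on C4a of A7 guarantees that ring B closes on ring A. In that respect this road is more secure than the chosen plan, whose regiocontrol rests on a phenoxide cyclisation.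
- Weak points: the auxiliary and copper are stoichiometric. The β-aryl group of A6 is flanked by bromine and methoxyl, so the acceptor is hindered and twisted. After the key step the acyl carbon (C3) must be homologated, C4 brought in through the bromide and the ring closed by condensation. An isopropyl ether must finally be cleaved by a Lewis acid beside the enal. The overall length is similar.
- Comparison: the chosen plan offers a catalytic, unhindered C1–C2 bond formation from cheap materials. It pays with a less secure ring closure and a late formylation.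

Key step: step 5

Assumption: the (5aR,10bS) precatalyst is taken to give the (3S,4S) lactone 12, by analogy with the sense of induction of related azolium enolate annulations; if the opposite series forms, the (5aS,10bR) salt is used and nothing else changes.

## Route

Step 1
Reactants: 1 2,3-dihydroxybenzaldehyde
Product: 2 3-(benzyloxy)-2-hydroxybenzaldehyde
Conditions: NaH (2.2 equiv), DMSO, rt; BnBr (1.0 equiv), rt; aq. HCl
Reagents that add atoms: benzyl bromide, BrCc1ccccc1
Why: Williamson ether synthesis on the dianion; the 2-phenoxide is conjugated and chelated with the formyl group, so the 3-phenoxide is the more nucleophilic oxygen and should take the single equivalent of benzyl bromide.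

Step 2
Reactants: 3 4-bromoveratrole (4-bromo-1,2-dimethoxybenzene); 2 3-(benzyloxy)-2-hydroxybenzaldehyde
Product: 5 2-(benzyloxy)-6-[(3,4-dimethoxyphenyl)(hydroxy)methyl]phenol (racemic), via 3,4-dimethoxyphenylmagnesium bromide 4 (not isolated)
Conditions: 3, Mg, I2 (cat.), THF, 45 °C (2.5 equiv of 4); then 2, THF, 0 °C → rt; aq. NH4Cl
Reagents that add atoms: none
Why: Grignard addition to an aldehyde; the first equivalent of 4 is consumed by the phenol and the second adds to the carbonyl. The new carbinol centre is racemic and is erased in step 5.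

Step 3
Reactants: 5 2-(benzyloxy)-6-[(3,4-dimethoxyphenyl)(hydroxy)methyl]phenol; 6 sodium p-toluenesulfinate
Product: 7 2-(benzyloxy)-6-[(3,4-dimethoxyphenyl)(4-methylbenzenesulfonyl)methyl]phenol (racemic)
Conditions: 6 (1.5 equiv), TsOH·H2O (1.5 equiv), CH2Cl2, rt
Reagents that add atoms: none
Why: Acid-promoted SN1-type substitution; the benzhydrol ionises easily (ortho-hydroxy and para-methoxy stabilisation) and the sulfinate should attack through sulfur to give a stable sulfone.

Step 4
Reactants: 8 pent-4-enal
Product: 9 2-chloropent-4-enal (racemic)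
Conditions: NCS (1.05 equiv), DL-proline (10 mol%), CH2Cl2, 0 °C → rt; pentane, short silica plug, used at once
Reagents that add atoms: N-chlorosuccinimide, O=C1CCC(=O)N1Cl
Why: Enamine-mediated α-chlorination of an aldehyde; racemic 9 is sufficient because its stereocentre disappears in enolate 11.

Step 5
Reactants: 7 2-(benzyloxy)-6-[(3,4-dimethoxyphenyl)(4-methylbenzenesulfonyl)methyl]phenol; 9 2-chloropent-4-enal
Product: 12 (3S,4S)-8-(benzyloxy)-4-(3,4-dimethoxyphenyl)-3-(prop-2-en-1-yl)-3,4-dihydro-2H-chromen-2-one (cis), via ortho-quinone methide 10 (not isolated), via azolium enolate 11 (not isolated)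
Conditions: (5aR,10bS)-2-mesityl-5a,10b-dihydro-4H,6H-indeno[2,1-b][1,2,4]triazolo[4,3-d][1,4]oxazin-2-ium tetrafluoroborate (10 mol%), Cs2CO3 (2.5 equiv), 4 Å MS, toluene, 0 °C → rt, 9 (1.5 equiv) added slowly
Reagents that add atoms: none
Why: Cs2CO3 deprotonates the phenol of 7 and expels p-toluenesulfinate (E1cB) to give the E-configured ortho-quinone methide 10 at low concentration, which erases the stereocentre of racemic 7. The carbene freed from the triazolium salt adds to 9, and loss of HCl from the adduct gives the (Z)-azolium enolate 11, which erases the stereocentre of racemic 9 as well. The enolate carbon (later C2) adds to the methide carbon (later C1) in a conjugate addition that rearomatises ring A, and the C8 phenoxide then acylates the acyl azolium and releases the carbene. The closest known reaction type is the carbene-catalysed formal (4+2) annulation of azolium enolates from α-chloroaldehydes with ortho-quinone methides generated in situ from 2-(sulfonylmethyl)phenols, which gives cis-3,4-disubstituted dihydrocoumarins. The one ring formed, the δ-lactone, closes by 6-exo-trig O-acylation (seen as a cycloaddition, an asynchronous endo oxa-Diels–Alder pathway). The configuration at the lactone α-carbon (C2) is set by the aminoindane backbone of the catalyst, which shields one face of the enolate, and that at the benzylic carbon (C1) follows from the endo approach of the E-methide, which places aryl and allyl groups cis. The step needs C–C bond formation at the exocyclic carbon instead of re-addition of sulfinate, and the kinetic cis product instead of its trans epimer; the first should be secured by the polarisation of 10 and the reversibility of heteroatom additions, the second by the heterogeneous base, slow addition of 9 and immediate filtration and reduction.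

Step 6
Reactants: 12 (3S,4S)-8-(benzyloxy)-4-(3,4-dimethoxyphenyl)-3-(prop-2-en-1-yl)-3,4-dihydro-2H-chromen-2-one
Product: 13 2-(benzyloxy)-6-[(1S,2S)-1-(3,4-dimethoxyphenyl)-2-(hydroxymethyl)pent-4-en-1-yl]phenol
Conditions: LiAlH4 (2 equiv), THF, −20 → 0 °C; EtOAc, aq. sodium potassium tartrate
Reagents that add atoms: none
Why: Hydride reduction of an aryl ester to phenol and primary alcohol; the activated lactone should be reduced well below 0 °C, faster than any alkoxide can epimerise the α-centre, and no stereocentre is touched.

Step 7
Reactants: 13 2-(benzyloxy)-6-[(1S,2S)-1-(3,4-dimethoxyphenyl)-2-(hydroxymethyl)pent-4-en-1-yl]phenol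
Product: 14 (2S)-2-[(S)-[3-(benzyloxy)-2-methoxyphenyl](3,4-dimethoxyphenyl)methyl]pent-4-en-1-ol
Conditions: MeI (1.5 equiv), K2CO3 (2 equiv), DMF, rt
Reagents that add atoms: iodomethane, CI
Why: Williamson methylation under carbonate; only the phenol is deprotonated, so the primary alcohol should stay free and the C8 methoxyl of the target is in place.

Step 8
Reactants: 14 (2S)-2-[(S)-[3-(benzyloxy)-2-methoxyphenyl](3,4-dimethoxyphenyl)methyl]pent-4-en-1-ol
Product: 15 {[(2S)-2-[(S)-[3-(benzyloxy)-2-methoxyphenyl](3,4-dimethoxyphenyl)methyl]pent-4-en-1-yl]oxy}(tert-butyl)diphenylsilane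
Conditions: TBDPSCl (1.2 equiv), imidazole (2.5 equiv), DMF, rt
Reagents that add atoms: tert-butyl(chloro)diphenylsilane, CC(C)(C)[Si](Cl)(c1ccccc1)c1ccccc1
Why: Standard silylation of a primary alcohol; the TBDPS ether is chosen because it should withstand hydrogenolysis, carbonate in methanol, catalytic acid and POCl3/DMF.

Step 9
Reactants: 15 {[(2S)-2-[(S)-[3-(benzyloxy)-2-methoxyphenyl](3,4-dimethoxyphenyl)methyl]pent-4-en-1-yl]oxy}(tert-butyl)diphenylsilane
Product: 16 (3S,4S)-4-[3-(benzyloxy)-2-methoxyphenyl]-3-{[(tert-butyldiphenylsilyl)oxy]methyl}-4-(3,4-dimethoxyphenyl)butanal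
Conditions: O3, CH2Cl2, Sudan Red 7B (indicator), −78 °C; then PPh3, −78 °C → rt
Reagents that add atoms: ozone, [O-][O+]=O
Why: Ozonolysis with reductive work-up; the monosubstituted alkene reacts much faster than the alkoxyarenes and the dye marks the end point, so the aldehyde carbon that becomes C4 is unmasked.

Step 10
Reactants: 16 (3S,4S)-4-[3-(benzyloxy)-2-methoxyphenyl]-3-{[(tert-butyldiphenylsilyl)oxy]methyl}-4-(3,4-dimethoxyphenyl)butanal
Product: 17 (3S,4S)-3-{[(tert-butyldiphenylsilyl)oxy]methyl}-4-(3,4-dimethoxyphenyl)-4-(3-hydroxy-2-methoxyphenyl)butanal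
Conditions: H2 (1 atm), 10% Pd/C, EtOAc, rt
Reagents that add atoms: none
Why: Hydrogenolysis of the aryl benzyl ether; an aliphatic aldehyde and a silyl ether should be inert at 1 atm in a non-alcoholic solvent.

Step 11
Reactants: 17 (3S,4S)-3-{[(tert-butyldiphenylsilyl)oxy]methyl}-4-(3,4-dimethoxyphenyl)-4-(3-hydroxy-2-methoxyphenyl)butanal
Product: 19 (7S,8S)-7-{[(tert-butyldiphenylsilyl)oxy]methyl}-8-(3,4-dimethoxyphenyl)-1-methoxy-7,8-dihydronaphthalen-2-ol, via tetralin-1,6-diol 18 (not isolated)
Conditions: K2CO3 (0.5 equiv), MeOH (0.01 M), 0 °C → rt; AcOH, concentrate; TsOH·H2O (10 mol%), PhMe, 50 °C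
Reagents that add atoms: none
Why: Intramolecular Lederer–Manasse-type hydroxyalkylation; the C7 phenoxide attacks the aldehyde through its para carbon C4a (6-(enolendo)-exo-trig), the only ring position the tether reaches, while ring C is not nucleophilic under base. The para-hydroxybenzylic alcohol 18 should then lose water under catalytic acid to give the conjugated C3=C4 alkene; C1 and C2 are not involved.

Step 12
Reactants: 19 (7S,8S)-7-{[(tert-butyldiphenylsilyl)oxy]methyl}-8-(3,4-dimethoxyphenyl)-1-methoxy-7,8-dihydronaphthalen-2-ol
Product: 20 tert-butyl{[(7S,8S)-7-{[(tert-butyldiphenylsilyl)oxy]methyl}-8-(3,4-dimethoxyphenyl)-1-methoxy-7,8-dihydronaphthalen-2-yl]oxy}dimethylsilane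
Conditions: TBSCl (1.3 equiv), imidazole (2.5 equiv), DMF, rt
Reagents that add atoms: tert-butyl(chloro)dimethylsilane, CC(C)(C)[Si](C)(C)Cl
Why: Silylation of the phenol; it removes the acidic O–H, which would be O-formylated, and keeps a para donor on the styrene for the next step.

Step 13
Reactants: 20 tert-butyl{[(7S,8S)-7-{[(tert-butyldiphenylsilyl)oxy]methyl}-8-(3,4-dimethoxyphenyl)-1-methoxy-7,8-dihydronaphthalen-2-yl]oxy}dimethylsilane
Product: 21 (3R,4S)-6-[(tert-butyldimethylsilyl)oxy]-3-{[(tert-butyldiphenylsilyl)oxy]methyl}-4-(3,4-dimethoxyphenyl)-5-methoxy-3,4-dihydronaphthalene-2-carbaldehyde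
Conditions: POCl3 (2 equiv), DMF, 0 → 50 °C; then aq. NaOAc, rt
Reagents that add atoms: N,N-dimethylformamide, CN(C)C=O; water, O
Why: Vilsmeier–Haack formylation of a styrene-type alkene, a reaction known for 1,2-dihydronaphthalenes; the chloroiminium ion attacks C3, the cation at C4 is stabilised by the para silyloxy group, and proton loss from C3 and hydrolysis give the enal. Veratrole-type rings are poor substrates for this reagent, and the cross-conjugated iminium does not acidify C2–H, so the stereocentres should be safe.

Step 14
Reactants: 21 (3R,4S)-6-[(tert-butyldimethylsilyl)oxy]-3-{[(tert-butyldiphenylsilyl)oxy]methyl}-4-(3,4-dimethoxyphenyl)-5-methoxy-3,4-dihydronaphthalene-2-carbaldehyde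
Product: 22 vitekwangin B, (3R,4S)-4-(3,4-dimethoxyphenyl)-6-hydroxy-3-(hydroxymethyl)-5-methoxy-3,4-dihydronaphthalene-2-carbaldehyde
Conditions: TBAF (3 equiv), AcOH (3 equiv), THF, 0 °C → rt
Reagents that add atoms: none
Why: Fluoride cleavage of the aryl and the primary silyl ether in one operation; buffering with AcOH should keep the phenoxide of the enal from base-induced loss of the hydroxymethyl group or aromatisation.

## Compound list

1 | 2,3-dihydroxybenzaldehyde | O=Cc1cccc(O)c1O | starting material
2 | 3-(benzyloxy)-2-hydroxybenzaldehyde | O=Cc1cccc(OCc2ccccc2)c1O | intermediate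
3 | 4-bromoveratrole (4-bromo-1,2-dimethoxybenzene) | COc1ccc(Br)cc1OC | starting material
4 | 3,4-dimethoxyphenylmagnesium bromide | COc1ccc([Mg]Br)cc1OC | intermediate (not isolated)
5 | 2-(benzyloxy)-6-[(3,4-dimethoxyphenyl)(hydroxy)methyl]phenol (racemic) | COc1ccc(C(O)c2cccc(OCc3ccccc3)c2O)cc1OC | intermediate
6 | sodium p-toluenesulfinate | Cc1ccc(S(=O)[O-])cc1.[Na+] | starting material
7 | 2-(benzyloxy)-6-[(3,4-dimethoxyphenyl)(4-methylbenzenesulfonyl)methyl]phenol (racemic) | COc1ccc(C(c2cccc(OCc3ccccc3)c2O)S(=O)(=O)c2ccc(C)cc2)cc1OC | intermediate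
8 | pent-4-enal | C=CCCC=O | starting material
9 | 2-chloropent-4-enal (racemic) | C=CCC(Cl)C=O | intermediate
10 | (6E)-2-(benzyloxy)-6-[(3,4-dimethoxyphenyl)methylidene]cyclohexa-2,4-dien-1-one | COc1ccc(/C=C2\C=CC=C(OCc3ccccc3)C2=O)cc1OC | intermediate (not isolated)
11 | (1Z)-1-[(5aR,10bS)-2-mesityl-5a,10b-dihydro-4H,6H-indeno[2,1-b][1,2,4]triazolo[4,3-d][1,4]oxazin-2-ium-1-yl]penta-1,4-dien-1-olate (catalyst-bound azolium enolate) | Cc1cc(C)c(c(C)c1)-[n+]1c(/C([O-])=C/CC=C)n2c(n1)CO[C@@H]1Cc3ccccc3[C@@H]12 | intermediate (not isolated)
12 | (3S,4S)-8-(benzyloxy)-4-(3,4-dimethoxyphenyl)-3-(prop-2-en-1-yl)-3,4-dihydro-2H-chromen-2-one (cis) | COc1ccc([C@H]2c3cccc(OCc4ccccc4)c3OC(=O)[C@H]2CC=C)cc1OC | intermediate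
13 | 2-(benzyloxy)-6-[(1S,2S)-1-(3,4-dimethoxyphenyl)-2-(hydroxymethyl)pent-4-en-1-yl]phenol | COc1ccc([C@@H](c2cccc(OCc3ccccc3)c2O)[C@@H](CO)CC=C)cc1OC | intermediate
14 | (2S)-2-[(S)-[3-(benzyloxy)-2-methoxyphenyl](3,4-dimethoxyphenyl)methyl]pent-4-en-1-ol | COc1ccc([C@@H](c2cccc(OCc3ccccc3)c2OC)[C@@H](CO)CC=C)cc1OC | intermediate
15 | {[(2S)-2-[(S)-[3-(benzyloxy)-2-methoxyphenyl](3,4-dimethoxyphenyl)methyl]pent-4-en-1-yl]oxy}(tert-butyl)diphenylsilane | COc1ccc([C@@H](c2cccc(OCc3ccccc3)c2OC)[C@@H](CO[Si](c2ccccc2)(c2ccccc2)C(C)(C)C)CC=C)cc1OC | intermediate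
16 | (3S,4S)-4-[3-(benzyloxy)-2-methoxyphenyl]-3-{[(tert-butyldiphenylsilyl)oxy]methyl}-4-(3,4-dimethoxyphenyl)butanal | COc1ccc([C@@H](c2cccc(OCc3ccccc3)c2OC)[C@@H](CO[Si](c2ccccc2)(c2ccccc2)C(C)(C)C)CC=O)cc1OC | intermediate
17 | (3S,4S)-3-{[(tert-butyldiphenylsilyl)oxy]methyl}-4-(3,4-dimethoxyphenyl)-4-(3-hydroxy-2-methoxyphenyl)butanal | COc1ccc([C@@H](c2cccc(O)c2OC)[C@@H](CO[Si](c2ccccc2)(c2ccccc2)C(C)(C)C)CC=O)cc1OC | intermediate
18 | (3S,4S)-3-{[(tert-butyldiphenylsilyl)oxy]methyl}-4-(3,4-dimethoxyphenyl)-5-methoxy-1,2,3,4-tetrahydronaphthalene-1,6-diol (C1 epimers) | COc1ccc([C@H]2c3c(ccc(O)c3OC)C(O)C[C@@H]2CO[Si](c2ccccc2)(c2ccccc2)C(C)(C)C)cc1OC | intermediate (not isolated)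
19 | (7S,8S)-7-{[(tert-butyldiphenylsilyl)oxy]methyl}-8-(3,4-dimethoxyphenyl)-1-methoxy-7,8-dihydronaphthalen-2-ol | COc1ccc([C@H]2c3c(ccc(O)c3OC)C=C[C@@H]2CO[Si](c2ccccc2)(c2ccccc2)C(C)(C)C)cc1OC | intermediate
20 | tert-butyl{[(7S,8S)-7-{[(tert-butyldiphenylsilyl)oxy]methyl}-8-(3,4-dimethoxyphenyl)-1-methoxy-7,8-dihydronaphthalen-2-yl]oxy}dimethylsilane | COc1ccc([C@H]2c3c(ccc(O[Si](C)(C)C(C)(C)C)c3OC)C=C[C@@H]2CO[Si](c2ccccc2)(c2ccccc2)C(C)(C)C)cc1OC | intermediate
21 | (3R,4S)-6-[(tert-butyldimethylsilyl)oxy]-3-{[(tert-butyldiphenylsilyl)oxy]methyl}-4-(3,4-dimethoxyphenyl)-5-methoxy-3,4-dihydronaphthalene-2-carbaldehyde | COc1ccc([C@H]2c3c(ccc(O[Si](C)(C)C(C)(C)C)c3OC)C=C(C=O)[C@@H]2CO[Si](c2ccccc2)(c2ccccc2)C(C)(C)C)cc1OC | intermediate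
22 | vitekwangin B, (3R,4S)-4-(3,4-dimethoxyphenyl)-6-hydroxy-3-(hydroxymethyl)-5-methoxy-3,4-dihydronaphthalene-2-carbaldehyde | COc1ccc([C@H]2c3c(ccc(O)c3OC)C=C(C=O)[C@@H]2CO)cc1OC | target

## Step count and risks

Total: 14 steps. Longest linear sequence: 13 steps (from 1 through steps 1–3 and 5–14; step 4 is a one-step side branch).

**Step 5 (key step).** The methide 10 is stabilised by its dimethoxyphenyl group and crowded at the phenoxide by the neighbouring benzyloxy group, so capture of the enolate may be slow. The labile chloroaldehyde could then decompose by self-condensation, and the kinetic cis lactone could epimerise at its α-carbon under the carbonate. Fallback: the same azolium enolate is generated from a stable activated ester. Starting from 7, 4-nitrophenyl pent-4-enoate F1 (from pent-4-enoyl chloride and 4-nitrophenol) is used with the same triazolium salt and Cs2CO3 (1.2 equiv) in toluene. The carbene acylates on the ester and is deprotonated to the enolate without release of chloride, so less base is present and the ester can be used in excess. The route is rejoined at 12.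

**Step 11.** The aldehyde is enolisable, so intermolecular aldol condensation may outrun the para attack of the phenoxide, or the reversible addition may fail to move forward. The electron-rich hydroxystyrene may also oligomerise during the acid treatment. Fallback: a phenolic Mannich (Betti-type) closure. Starting from 17, pyrrolidine (1.2 equiv) and AcOH (cat.) in EtOH at rt convert the aldehyde into its iminium ion, which the free phenol should attack through C4a under near-neutral conditions where ring C is inert. This gives (7S,8S)-7-{[(tert-butyldiphenylsilyl)oxy]methyl}-8-(3,4-dimethoxyphenyl)-1-methoxy-5-(pyrrolidin-1-yl)-5,6,7,8-tetrahydronaphthalen-2-ol F2. Warming F2 in toluene expels pyrrolidine through the para-quinone methide, which tautomerises to the styrene. The route is rejoined at 19.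

**Step 13.** The silyloxy group is a weaker donor than an alkoxy group, so the alkene may react only under forcing conditions, under which attack on ring A (C6) or ring C, attack on the primary silyl ether, or aromatisation could interfere. Fallback from 20, with the formyl carbon introduced by carbonylation:
- Hydroboration–oxidation (BH3·THF; H2O2, NaOH) places oxygen on C3, since hydride goes to the benzylic C4. This gives (3S,4S)-6-[(tert-butyldimethylsilyl)oxy]-3-{[(tert-butyldiphenylsilyl)oxy]methyl}-4-(3,4-dimethoxyphenyl)-5-methoxy-1,2,3,4-tetrahydronaphthalen-2-ol F3.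
- Dess–Martin oxidation gives (3S,4S)-6-[(tert-butyldimethylsilyl)oxy]-3-{[(tert-butyldiphenylsilyl)oxy]methyl}-4-(3,4-dimethoxyphenyl)-5-methoxy-3,4-dihydronaphthalen-2(1H)-one F4.
- KN(SiMe3)2 and PhNTf2 at −78 °C enolise toward the benzylic C4 and give (3S,4S)-6-[(tert-butyldimethylsilyl)oxy]-3-{[(tert-butyldiphenylsilyl)oxy]methyl}-4-(3,4-dimethoxyphenyl)-5-methoxy-3,4-dihydronaphthalen-2-yl trifluoromethanesulfonate F5.
- Reductive carbonylation (Pd(OAc)2, dppp, CO 1 atm, Et3SiH, Et3N, DMF, 70 °C) returns to the route at 21.

**Step 1.** Alkylation of the dianion may not be fully regioselective, and the 2-O-benzyl and bis-benzyl ethers are hard to separate from 2. Fallback: starting from 1, exhaustive benzylation (BnBr, K2CO3, DMF) gives 2,3-bis(benzyloxy)benzaldehyde F6. MgBr2·OEt2 in toluene/Et2O then removes, by chelation to the formyl oxygen, only the benzyl group ortho to the carbonyl. The route is rejoined at 2.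

## Further compounds

F1 | step 5 | 4-nitrophenyl pent-4-enoate | C=CCCC(=O)Oc1ccc(cc1)[N+](=O)[O-]
F2 | step 11 | (7S,8S)-7-{[(tert-butyldiphenylsilyl)oxy]methyl}-8-(3,4-dimethoxyphenyl)-1-methoxy-5-(pyrrolidin-1-yl)-5,6,7,8-tetrahydronaphthalen-2-ol (C5 epimers) | COc1ccc([C@H]2c3c(ccc(O)c3OC)C(N3CCCC3)C[C@@H]2CO[Si](c2ccccc2)(c2ccccc2)C(C)(C)C)cc1OC
F3 | step 13 | (3S,4S)-6-[(tert-butyldimethylsilyl)oxy]-3-{[(tert-butyldiphenylsilyl)oxy]methyl}-4-(3,4-dimethoxyphenyl)-5-methoxy-1,2,3,4-tetrahydronaphthalen-2-ol (C2 epimers) | COc1ccc([C@H]2c3c(ccc(O[Si](C)(C)C(C)(C)C)c3OC)CC(O)[C@@H]2CO[Si](c2ccccc2)(c2ccccc2)C(C)(C)C)cc1OC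
F4 | step 13 | (3S,4S)-6-[(tert-butyldimethylsilyl)oxy]-3-{[(tert-butyldiphenylsilyl)oxy]methyl}-4-(3,4-dimethoxyphenyl)-5-methoxy-3,4-dihydronaphthalen-2(1H)-one | COc1ccc([C@H]2c3c(ccc(O[Si](C)(C)C(C)(C)C)c3OC)CC(=O)[C@@H]2CO[Si](c2ccccc2)(c2ccccc2)C(C)(C)C)cc1OC
F5 | step 13 | (3S,4S)-6-[(tert-butyldimethylsilyl)oxy]-3-{[(tert-butyldiphenylsilyl)oxy]methyl}-4-(3,4-dimethoxyphenyl)-5-methoxy-3,4-dihydronaphthalen-2-yl trifluoromethanesulfonate | COc1ccc([C@H]2c3c(ccc(O[Si](C)(C)C(C)(C)C)c3OC)C=C(OS(=O)(=O)C(F)(F)F)[C@@H]2CO[Si](c2ccccc2)(c2ccccc2)C(C)(C)C)cc1OC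
F6 | step 1 | 2,3-bis(benzyloxy)benzaldehyde | O=Cc1cccc(OCc2ccccc2)c1OCc1ccccc1
A1 | alternative 1 | 4-isopropoxy-3-methoxy-2-(trimethylsilyl)phenyl trifluoromethanesulfonate | COc1c(OC(C)C)ccc(OS(=O)(=O)C(F)(F)F)c1[Si](C)(C)C
A2 | alternative 1 | 1-[(3E)-4-(3,4-dimethoxyphenyl)buta-1,3-dien-2-yl]-2-(methoxymethyl)pyrrolidine (auxiliary drawn without its configuration here and in A3) | C=C(/C=C/c1ccc(OC)c(OC)c1)N1CCCC1COC
A3 | alternative 1 | 1-[(4S)-4-(3,4-dimethoxyphenyl)-6-isopropoxy-5-methoxy-1,4-dihydronaphthalen-2-yl]-2-(methoxymethyl)pyrrolidine | COc1ccc([C@@H]2C=C(N3CCCC3COC)Cc3ccc(OC(C)C)c(OC)c32)cc1OC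
A4 | alternative 2 | (2E)-3-(3,4-dimethoxyphenyl)prop-2-en-1-yl (2E)-3-(3,3-dimethoxy-4-oxocyclohexa-1,5-dien-1-yl)prop-2-enoate | COC1(OC)C=C(/C=C/C(=O)OC/C=C/c2ccc(OC)c(OC)c2)C=CC1=O
A5 | alternative 2 | (3aR,4S)-4-(3,4-dimethoxyphenyl)-6-hydroxy-5-methoxy-3a,4-dihydronaphtho[2,3-c]furan-1(3H)-one | COc1ccc([C@H]2c3c(ccc(O)c3OC)C=C4C(=O)OC[C@H]24)cc1OC
A6 | alternative 3 | (4R)-3-[(2E)-3-(6-bromo-3-isopropoxy-2-methoxyphenyl)prop-2-enoyl]-4-phenyl-1,3-oxazolidin-2-one | COc1c(OC(C)C)ccc(Br)c1/C=C/C(=O)N1C(=O)OC[C@H]1c1ccccc1
A7 | alternative 3 | (4R)-3-[(2S,3S)-3-(6-bromo-3-isopropoxy-2-methoxyphenyl)-3-(3,4-dimethoxyphenyl)-2-(hydroxymethyl)propanoyl]-4-phenyl-1,3-oxazolidin-2-one | COc1ccc([C@H]([C@@H](CO)C(=O)N2C(=O)OC[C@H]2c2ccccc2)c2c(Br)ccc(OC(C)C)c2OC)cc1OC
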